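A direct plan would condense O-allyl/O-methyl protected aromatic partners to the racemic flavanone A1, shift its aryl group from C2 to C3 with a hypervalent-iodine oxidant and move both allyl groups to carbon by a double Claisen rearrangement, which would give the diallyl isoflavone A2. A strong Lewis acid would then strip the methyl ethers to the diallyl tetraphenol A3, a double cross-metathesis would turn both allyl groups into prenyl groups to reach the diprenyl tetraphenol A4 (isoangustone A), and oxidation of the free catechol of A4 would close ring D last.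
Weak point 1, the final oxidative closure of ring D on the unprotected tetraphenol A4: it would have no precedent, and the oxidant would meet the electron-rich prenylated ring A and the product chromene in the very last step.
Weak point 2, the Lewis-acid demethylation of A2 to A3: the methyl ethers would be carried through most of the route only to be removed by a reagent that can hydrohalogenate or cyclise allyl groups ortho to phenols, a protecting-group stretch that builds nothing.
Weak point 3, the allyl-then-metathesis detour from A3 to A4 together with the flavanone/aryl-shift sequence through A1: many operations (one a high-temperature rearrangement, one a metathesis on a free catechol) would be spent on placing one aryl group and two prenyl-derived units.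

**Retrosynthetic overview**
Ring A (C4a, C5, C6, C7, C8, C8a) is not taken from a phloroglucinol but made last: cutting C5–C6 and C7–C8 leads to the 3-aryl-4-pyranone 14 (ring C, whose methyl group becomes C8 and whose ester carbon becomes C5) and ethyl 5-methylhex-4-enoate 17 (C1 becomes C7; C2, which carries the prenyl chain, becomes C6).
Ring order: D first (propargyl Claisen/oxa-6π on methyl homovanillate, regiochemistry fixed by the methyl ether), then C (C-acylation of ethyl acetoacetate, C1 insertion, pyranone closure), then A in the key step.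
The design removes the C6/C8 prenylation question (connectivity decides it), needs no protecting group on ring A, and lets no Lewis acid or oxidant meet the prenyl group or the finished isoflavone; the single protecting group is an aryl silyl ether removed by fluoride.

Key step: step 7

Remark: Ar stands for the 2,2-dimethyl-8-(triisopropylsilyloxy)-2H-chromen-6-yl group; 11 and 18 are drawn as keto tautomers although both should be largely enolised, which does not change the connectivity.

Step 1
Reactants: 1 methyl 2-(4-hydroxy-3-methoxyphenyl)acetate (methyl homovanillate); 2 3-chloro-3-methylbut-1-yne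
Product: 4 methyl 2-(8-methoxy-2,2-dimethyl-2H-chromen-6-yl)acetate, via aryl propargyl ether 3 (not isolated)
Conditions: 2 (1.5 equiv), K2CO3 (2 equiv), KI (0.2 equiv), CuI (5 mol %), acetone, reflux, 16 h; filter, evaporate; then PhNEt2, 180 °C, 2 h
Reagents that add atoms: 3-chloro-3-methylbut-1-yne (2), C#CC(C)(C)Cl
Why: CuI-assisted O-alkylation of the only free phenol, then aromatic propargyl Claisen rearrangement to the only free ortho position (the other carries OMe), [1,5]-H shift and oxa-6π electrocyclisation, so ring D closes on the former 4-OH with the regiochemistry fixed by the methyl ether and without a stereocentre.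

Step 2
Reactants: 4 methyl 2-(8-methoxy-2,2-dimethyl-2H-chromen-6-yl)acetate
Product: 5 2-(8-hydroxy-2,2-dimethyl-2H-chromen-6-yl)acetic acid
Conditions: NaSEt (5 equiv), DMF, 120 °C, 3 h; then cold dilute HCl to pH 3
Reagents that add atoms: none
Why: Thiolate SN2 dealkylation, which cleaves the aryl methyl ether and the methyl ester at their methyl carbons in one basic operation, cannot attack the tertiary chromene ether, spares the acid-sensitive 2H-chromene that a Lewis acid would destroy, and frees the acid needed for step 4.

Step 3
Reactants: 5 2-(8-hydroxy-2,2-dimethyl-2H-chromen-6-yl)acetic acid; 6 chlorotriisopropylsilane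
Product: 8 2-[2,2-dimethyl-8-(triisopropylsilyloxy)-2H-chromen-6-yl]acetic acid (ArCH2CO2H), via bis-silyl derivative 7 (not isolated)
Conditions: i-Pr3SiCl (2.3 equiv), imidazole (5 equiv), DMF, rt, 12 h; then K2CO3 (1.5 equiv), THF–MeOH–H2O, 0 °C, 1 h; citric acid to pH 4
Reagents that add atoms: chlorotriisopropylsilane (6), CC(C)[Si](Cl)(C(C)C)C(C)C
Why: Silylation of phenol and acid followed by selective hydrolysis of the labile silyl ester, which leaves a bulky aryl silyl ether that should survive amide bases and alkoxide and can be removed by fluoride without acid.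

Step 4
Reactants: 8 ArCH2CO2H; 9 ethyl acetoacetate
Product: 11 ethyl 2-acetyl-4-Ar-3-oxobutanoate, via acid chloride 10 (not isolated)
Conditions: Me2C=C(Cl)NMe2 (1.1 equiv), CH2Cl2, 0 °C to rt, 1 h; then added to 9 (1.2 equiv), MgCl2 (1.2 equiv), pyridine (2.4 equiv), CH2Cl2, 0 °C to rt, 3 h; cold aqueous citric acid
Reagents that add atoms: ethyl acetoacetate (9), CCOC(=O)CC(C)=O
Why: Acid chloride formation with the chloroenamine under neutral conditions (no HCl near the chromene), then C-acylation of the magnesium chelate of ethyl acetoacetate, in which chelation directs the acyl group to carbon and not to oxygen.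

Step 5
Reactants: 11 ethyl 2-acetyl-4-Ar-3-oxobutanoate; 12 N,N-dimethylformamide dimethyl acetal
Product: 14 ethyl 5-Ar-2-methyl-4-oxo-4H-pyran-3-carboxylate, via enaminone 13 (not isolated)
Conditions: Me2NCH(OMe)2 (2 equiv), toluene, 80 °C, 3 h; then AcOH (5 equiv), 60 °C, 1 h
Reagents that add atoms: N,N-dimethylformamide dimethyl acetal (12), COC(OC)N(C)C
Why: Enaminone formation and cyclocondensation as in the deoxybenzoin route to isoflavones, in which the acetal condenses at the benzylic CH2 (more acidic than the acetyl CH3, as with arylacetones) and the acetyl enol oxygen then displaces dimethylamine in a 6-endo-trig addition–elimination to close ring C, the ester being unable to cyclise on an enamine carbon.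

Step 6
Reactants: 15 2-methylbut-3-en-2-ol; 16 triethyl orthoacetate
Product: 17 ethyl 5-methylhex-4-enoate
Conditions: 16 (3 equiv), EtCO2H (5 mol %), 140 °C, 6 h, EtOH distilled off
Reagents that add atoms: triethyl orthoacetate (16), CCOC(C)(OCC)OCC
Why: Johnson–Claisen rearrangement, in which the mixed ketene acetal of the tertiary allylic alcohol undergoes a [3,3] shift to the ester that already holds the later C7, C6 and the intact prenyl group, with no E/Z question because the new alkene ends in CMe2.

Step 7
Reactants: 14 ethyl 5-Ar-2-methyl-4-oxo-4H-pyran-3-carboxylate; 17 ethyl 5-methylhex-4-enoate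
Product: 19 5,7-dihydroxy-3-Ar-6-(3-methylbut-2-enyl)-4H-chromen-4-one, via keto ester 18 (not isolated)
Conditions: 14 added to LiN(SiMe3)2 (2.2 equiv), THF, −78 °C, 30 min; 17 (1.5 equiv), −78 to 0 °C, 2 h; then LiN(i-Pr)2 (2.0 equiv), −78 °C to rt, 3 h; AcOH, −20 °C
Reagents that add atoms: ethyl 5-methylhex-4-enoate (17), CCOC(=O)CCC=C(C)C
Why: Proposed new method: LiN(SiMe3)2 deprotonates the methyl group of 14 (vinylogous to both the ring carbonyl and the ester), the lithiated pyranone is acylated at that carbon by 17 (Claisen condensation, C7–C8 bond), the second equivalent of silylamide takes the far more acidic C8–H of keto ester 18 so that the methyl anion is not quenched, and LiN(i-Pr)2 then deprotonates the other α-carbon of the ketone (C6, the former C2 of 17, which carries the prenyl chain) so that the 1,3-dianion attacks the pyranone ester (Dieckmann-type C5–C6 bond), loses ethoxide and enolises twice to the aromatic 5,7-diol. The closest known reaction types are the acylation of γ-lithiated 2-methyl-4-pyranones and 2-methylchromones, the base-induced closure of 2-(2-oxoalkyl)benzoates to naphthalene-1,3-diols and the Michael–Dieckmann annulation of o-toluate anions, whereas a Claisen–Dieckmann cascade that builds a phloroglucinol-type ring on a 4-pyranone has no direct precedent. Ring A closes as a 6-(enolendo)-exo-trig acyl substitution onto the preformed pyranone ring C, with ring D already in place on the aryl group. No stereocentre is formed. The step needs acylation at the methyl carbon (the only acidic C–H of 14), ring closure through carbon and not oxygen (the dianion carbon is the most nucleophilic site, aldol addition to the ring carbonyl C4 is reversible, and the aromatic bis-phenoxide is the irreversible sink) and the prenyl group at C6 and not C8, which connectivity fixes because C6 is the α-carbon of 17 and can only end between C5 and C7. Ring A therefore never needs protection and the prenyl group enters in the last C–C bond-forming step.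

Step 8
Reactants: 19 5,7-dihydroxy-3-Ar-6-(3-methylbut-2-enyl)-4H-chromen-4-one
Product: 20 gancaonin H
Conditions: Bu4NF (1.2 equiv), AcOH (1.2 equiv), THF, 0 °C, 30 min
Reagents that add atoms: none
Why: Fluoride cleavage of the aryl silyl ether, buffered with AcOH so that the isoflavone is not held as a phenoxide in base, under which the prenyl group, the chromene and the chromenone should be inert and no stereocentre is involved (the target is achiral).

**Compound list**
1 | methyl 2-(4-hydroxy-3-methoxyphenyl)acetate (methyl homovanillate) | COC(=O)Cc1ccc(O)c(OC)c1 | starting material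
2 | 3-chloro-3-methylbut-1-yne | C#CC(C)(C)Cl | starting material
3 | methyl 2-[3-methoxy-4-(2-methylbut-3-yn-2-yloxy)phenyl]acetate | COC(=O)Cc1ccc(OC(C)(C)C#C)c(OC)c1 | intermediate (not isolated)
4 | methyl 2-(8-methoxy-2,2-dimethyl-2H-chromen-6-yl)acetate | COC(=O)Cc1cc(OC)c2OC(C)(C)C=Cc2c1 | intermediate
5 | 2-(8-hydroxy-2,2-dimethyl-2H-chromen-6-yl)acetic acid | OC(=O)Cc1cc(O)c2OC(C)(C)C=Cc2c1 | intermediate
6 | chlorotriisopropylsilane | CC(C)[Si](Cl)(C(C)C)C(C)C | starting material
7 | triisopropylsilyl 2-[2,2-dimethyl-8-(triisopropylsilyloxy)-2H-chromen-6-yl]acetate | CC(C)[Si](OC(=O)Cc1cc(O[Si](C(C)C)(C(C)C)C(C)C)c2OC(C)(C)C=Cc2c1)(C(C)C)C(C)C | intermediate (not isolated)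
8 | 2-[2,2-dimethyl-8-(triisopropylsilyloxy)-2H-chromen-6-yl]acetic acid | OC(=O)Cc1cc(O[Si](C(C)C)(C(C)C)C(C)C)c2OC(C)(C)C=Cc2c1 | intermediate
9 | ethyl acetoacetate | CCOC(=O)CC(C)=O | starting material
10 | 2-[2,2-dimethyl-8-(triisopropylsilyloxy)-2H-chromen-6-yl]acetyl chloride | O=C(Cl)Cc1cc(O[Si](C(C)C)(C(C)C)C(C)C)c2OC(C)(C)C=Cc2c1 | intermediate (not isolated)
11 | ethyl 2-acetyl-4-[2,2-dimethyl-8-(triisopropylsilyloxy)-2H-chromen-6-yl]-3-oxobutanoate | CCOC(=O)C(C(C)=O)C(=O)Cc1cc(O[Si](C(C)C)(C(C)C)C(C)C)c2OC(C)(C)C=Cc2c1 | intermediate
12 | N,N-dimethylformamide dimethyl acetal | COC(OC)N(C)C | starting material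
13 | ethyl 2-acetyl-5-(dimethylamino)-4-[2,2-dimethyl-8-(triisopropylsilyloxy)-2H-chromen-6-yl]-3-oxopent-4-enoate (enamine geometry not fixed; both isomers cyclise) | CCOC(=O)C(C(C)=O)C(=O)C(=CN(C)C)c1cc(O[Si](C(C)C)(C(C)C)C(C)C)c2OC(C)(C)C=Cc2c1 | intermediate (not isolated)
14 | ethyl 5-[2,2-dimethyl-8-(triisopropylsilyloxy)-2H-chromen-6-yl]-2-methyl-4-oxo-4H-pyran-3-carboxylate | CCOC(=O)c1c(C)occ(-c2cc(O[Si](C(C)C)(C(C)C)C(C)C)c3OC(C)(C)C=Cc3c2)c1=O | intermediate
15 | 2-methylbut-3-en-2-ol | C=CC(C)(C)O | starting material
16 | triethyl orthoacetate | CCOC(C)(OCC)OCC | starting material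
17 | ethyl 5-methylhex-4-enoate | CCOC(=O)CCC=C(C)C | intermediate
18 | ethyl 5-[2,2-dimethyl-8-(triisopropylsilyloxy)-2H-chromen-6-yl]-2-(6-methyl-2-oxohept-5-enyl)-4-oxo-4H-pyran-3-carboxylate | CCOC(=O)c1c(CC(=O)CCC=C(C)C)occ(-c2cc(O[Si](C(C)C)(C(C)C)C(C)C)c3OC(C)(C)C=Cc3c2)c1=O | intermediate (not isolated)
19 | 5,7-dihydroxy-3-[2,2-dimethyl-8-(triisopropylsilyloxy)-2H-chromen-6-yl]-6-(3-methylbut-2-enyl)-4H-chromen-4-one | CC(C)=CCc1c(O)cc2occ(-c3cc(O[Si](C(C)C)(C(C)C)C(C)C)c4OC(C)(C)C=Cc4c3)c(=O)c2c1O | intermediate
20 | gancaonin H (achiral) | CC(C)=CCc1c(O)cc2occ(-c3cc(O)c4c(c3)C=CC(C)(C)O4)c(=O)c2c1O | target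

**Step count**
Total: 8 steps. Longest linear sequence: 7 steps (steps 1 to 5, 7 and 8); step 6 is a one-step side branch.

**Steps most likely to fail**

Step 7 (Proposed new method). What may go wrong: the lithiated methyl group is quenched by the more acidic keto ester as it forms; the ester self-condenses; the second deprotonation is incomplete so that ring A does not close, or closes through oxygen to a lactone; carbanions add to the unsubstituted C6–H position of the pyranone. The fallback would set out from 14 and 17 and come back at 19, separating the two bond formations into known reaction types. Ester 17 would be converted into N-methoxy-N,5-dimethylhex-4-enamide F1 (MeNHOMe·HCl, i-PrMgCl, THF, −20 °C). Lithiated 14 (one equivalent of LiN(SiMe3)2, −78 °C) would be acylated by F1, whose chelated adduct does not release the ketone before work-up, so that no proton transfer interferes and keto ester 18 would be isolated. Ring A would then be closed in a separate operation under equilibrating alkoxide conditions (NaOMe, MeOH, or t-BuOK, THF, rt to 50 °C), the known base-induced Claisen closure of 2-(2-oxoalkyl)aroates to arene-1,3-diols, in which a lactone formed through oxygen is reopened by alkoxide and drains to the aromatic diol 19; a silyl ether lost under these conditions would simply give 20.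

Step 5. What may go wrong: condensation at the acetyl methyl group and not at the benzylic carbon; O-methylation of the acidic enol by the acetal; loss of the acetyl group by methanolysis or aminolysis of the triacylmethane. The fallback would set out from 8 and come back at 14, placing the C1 unit on the benzylic carbon before the acetoacetate is attached. Acid 8 would be esterified to methyl 2-[2,2-dimethyl-8-(triisopropylsilyloxy)-2H-chromen-6-yl]acetate F2 (MeI, K2CO3, DMF). Claisen formylation and O-methylation (HCO2Me, NaH, THF; then Me2SO4, K2CO3) would give methyl (E)-3-methoxy-2-[2,2-dimethyl-8-(triisopropylsilyloxy)-2H-chromen-6-yl]acrylate F3, and saponification (LiOH, THF–H2O) would give (E)-3-methoxy-2-[2,2-dimethyl-8-(triisopropylsilyloxy)-2H-chromen-6-yl]acrylic acid F4. Its acid chloride (chloroenamine as in step 4) would C-acylate the magnesium chelate of 9 to ethyl (E)-2-acetyl-5-methoxy-4-[2,2-dimethyl-8-(triisopropylsilyloxy)-2H-chromen-6-yl]-3-oxopent-4-enoate F5, which would close to 14 by displacement of methanol by the enol oxygen (DBU, or warm AcOH).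

Step 4. What may go wrong: ketene formation from the arylacetyl chloride and its dimerisation; O-acylation; deacetylation of 11 on work-up. The fallback would set out from 8 and come back at 11, building the tricarbonyl in the opposite order. Acid 8 would be activated with carbonyldiimidazole and extended with Mg(O2CCH2CO2Et)2 (decarboxylative Claisen condensation, THF, rt) to ethyl 4-[2,2-dimethyl-8-(triisopropylsilyloxy)-2H-chromen-6-yl]-3-oxobutanoate F6, which would be C-acetylated (AcCl, MgCl2, pyridine, CH2Cl2) to 11.

**Further compounds**
F1 | step 7 | N-methoxy-N,5-dimethylhex-4-enamide | CON(C)C(=O)CCC=C(C)C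
F2 | step 5 | methyl 2-[2,2-dimethyl-8-(triisopropylsilyloxy)-2H-chromen-6-yl]acetate | COC(=O)Cc1cc(O[Si](C(C)C)(C(C)C)C(C)C)c2OC(C)(C)C=Cc2c1
F3 | step 5 | methyl (E)-3-methoxy-2-[2,2-dimethyl-8-(triisopropylsilyloxy)-2H-chromen-6-yl]acrylate | CO/C=C(/C(=O)OC)c1cc(O[Si](C(C)C)(C(C)C)C(C)C)c2OC(C)(C)C=Cc2c1
F4 | step 5 | (E)-3-methoxy-2-[2,2-dimethyl-8-(triisopropylsilyloxy)-2H-chromen-6-yl]acrylic acid | CO/C=C(/C(=O)O)c1cc(O[Si](C(C)C)(C(C)C)C(C)C)c2OC(C)(C)C=Cc2c1
F5 | step 5 | ethyl (E)-2-acetyl-5-methoxy-4-[2,2-dimethyl-8-(triisopropylsilyloxy)-2H-chromen-6-yl]-3-oxopent-4-enoate | CCOC(=O)C(C(C)=O)C(=O)/C(=C/OC)c1cc(O[Si](C(C)C)(C(C)C)C(C)C)c2OC(C)(C)C=Cc2c1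
F6 | step 4 | ethyl 4-[2,2-dimethyl-8-(triisopropylsilyloxy)-2H-chromen-6-yl]-3-oxobutanoate | CCOC(=O)CC(=O)Cc1cc(O[Si](C(C)C)(C(C)C)C(C)C)c2OC(C)(C)C=Cc2c1
A1 | direct plan | rac-5-(allyloxy)-2-[4-(allyloxy)-3-methoxyphenyl]-7-methoxychroman-4-one | C=CCOc1ccc(C2CC(=O)c3c(OCC=C)cc(OC)cc3O2)cc1OC
A2 | direct plan | 6-allyl-3-(3-allyl-4-hydroxy-5-methoxyphenyl)-5-hydroxy-7-methoxy-4H-chromen-4-one | C=CCc1c(OC)cc2occ(-c3cc(CC=C)c(O)c(OC)c3)c(=O)c2c1O
A3 | direct plan | 6-allyl-3-(3-allyl-4,5-dihydroxyphenyl)-5,7-dihydroxy-4H-chromen-4-one | C=CCc1c(O)cc2occ(-c3cc(O)c(O)c(CC=C)c3)c(=O)c2c1O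
A4 | direct plan | isoangustone A | CC(C)=CCc1c(O)cc2occ(-c3cc(O)c(O)c(CC=C(C)C)c3)c(=O)c2c1O
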